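The route exploits the C3(OH)–C4H2–C5(OH) triad of the heptane chain, a pseudo-meso syn-1,3-diol whose two carbinols differ only through the distant guaiacyl (on C1) and syringyl (on C7) rings, so each must be set by reagent control. Both C–O bonds are traced back to C–B bonds and the chain is cut between C3 and C4. An enantioenriched α-lithiated 3-arylpropyl triisopropylbenzoate (guaiacyl half, C3 as carbenoid) adds to the primary boron of an enantioenriched 1,2-bis(pinacolboronate) (syringyl half, from asymmetric alkene diboration); 1,2-metallate migration of C4 from boron to C3 joins the halves, and one oxidation converts both C–B bonds into the diol.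

Key step: step 6

Remark on numbering: C1 is the benzylic CH2 on the 4-hydroxy-3-methoxyphenyl (guaiacyl) ring and C7 that on the 4-hydroxy-3,5-dimethoxyphenyl (syringyl) ring; in this numbering the target is (3S,5R), a syn-1,3-diol.
Assumption: the (S,S)-antipode of the TADDOL-derived phosphonite is taken to give (S)-8 in step 5; should the sense of induction be the opposite on this substrate, the (R,R)-ligand is used with no other change.

Step 1
Reactants: 1 3-(4-hydroxy-3-methoxyphenyl)propan-1-ol
Product: 2 3-[4-(benzyloxy)-3-methoxyphenyl]propan-1-ol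
Conditions: BnBr, K2CO3, acetone, reflux
Reagents that add atoms: benzyl bromide, BrCc1ccccc1
Why: Williamson ether synthesis; carbonate deprotonates only the phenol, so the aliphatic alcohol is left free.

Step 2
Reactants: 2 3-[4-(benzyloxy)-3-methoxyphenyl]propan-1-ol
Product: 3 3-[4-(benzyloxy)-3-methoxyphenyl]propyl 2,4,6-triisopropylbenzoate
Conditions: 2,4,6-triisopropylbenzoic acid, PPh3, DIAD, THF, 0 °C → rt
Reagents that add atoms: 2,4,6-triisopropylbenzoic acid, CC(C)c1cc(C(C)C)c(C(=O)O)c(C(C)C)c1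
Why: Mitsunobu esterification of an unhindered primary alcohol, the usual way to install the hindered benzoate that later directs α-lithiation and serves as leaving group.

Step 3
Reactants: 4 4-bromo-2,6-dimethoxyphenol
Product: 5 2-(benzyloxy)-5-bromo-1,3-dimethoxybenzene
Conditions: BnBr, K2CO3, DMF, rt
Reagents that add atoms: benzyl bromide, BrCc1ccccc1
Why: Williamson ether synthesis on the only acidic OH; the aryl bromide is inert under these conditions.

Step 4
Reactants: 5 2-(benzyloxy)-5-bromo-1,3-dimethoxybenzene; 6 but-3-en-1-ylzinc bromide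
Product: 7 2-(benzyloxy)-5-(but-3-en-1-yl)-1,3-dimethoxybenzene
Conditions: PdCl2(dppf) (3 mol %), THF, 60 °C
Reagents that add atoms: none
Why: Negishi sp2–sp3 cross-coupling; the wide-bite-angle dppf ligand favours reductive elimination over β-hydride elimination, so the terminal alkene should stay in place.

Step 5
Reactants: 7 2-(benzyloxy)-5-(but-3-en-1-yl)-1,3-dimethoxybenzene
Product: 8 (S)-2,2'-{4-[4-(benzyloxy)-3,5-dimethoxyphenyl]butane-1,2-diyl}bis(4,4,5,5-tetramethyl-1,3,2-dioxaborolane)
Conditions: B2pin2, Pt(dba)3 (1 mol %), (S,S)-3,5-diisopropylphenyl-TADDOL phenylphosphonite (1.2 mol %), THF, 60 °C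
Reagents that add atoms: bis(pinacolato)diboron, CC1(C)OB(OC1(C)C)B1OC(C)(C)C(C)(C)O1
Why: Pt(0)/TADDOL-phosphonite-catalysed enantioselective syn-1,2-diboration of a monosubstituted alkene (Morken diboration); ligand-controlled alkene insertion into Pt–B sets the secondary C–B centre (S), the future C5 carbinol, and the aryl ethers are inert.

Step 6
Reactants: 3 3-[4-(benzyloxy)-3-methoxyphenyl]propyl 2,4,6-triisopropylbenzoate; 8 (S)-1,2-bis(pinacolboronate)
Product: 12 (3S,5R)-1-[4-(benzyloxy)-3-methoxyphenyl]-7-[4-(benzyloxy)-3,5-dimethoxyphenyl]heptane-3,5-diol, via (R)-α-lithiated benzoate 9 (not isolated), via lithium boronate complex 10 (not isolated), via (3S,5R)-1,3-bis(pinacolboronate) 11 (not isolated)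
Conditions: s-BuLi, (+)-sparteine, Et2O, −78 °C, 5 h; then 8 (1.3 equiv), −78 °C → 35 °C, 16 h; then 2 M NaOH, 30% H2O2, THF, 0 °C → rt; chromatography
Reagents that add atoms: hydrogen peroxide, OO
Why: (+)-Sparteine/s-BuLi removes the pro-R hydrogen next to the benzoate oxygen of 3 (Hoppe-type deprotonation directed by the carbonyl) to give the configurationally stable (R)-lithio benzoate 9, which is captured with retention by the less hindered primary boron of 8 to give boronate complex 10. On warming, the CH2 group on boron migrates to the adjacent carbon anti to the departing triisopropylbenzoate (1,2-metallate rearrangement, inversion at the carbenoid carbon), and this migration forms the bond between the guaiacyl-side carbinol carbon C3 and the central methylene C4. The closest known reaction type is the lithiation–borylation (Matteson-type) homologation of 1,2-bis(boronic esters) at the primary boron; no ring is closed. C3 is set by the chiral diamine (reagent control) and relayed stereospecifically, C5 is the C–B centre from step 5, and NaOH/H2O2 replaces both C–B bonds by C–OH with retention to give the syn (3S,5R) diol. The step needs regioselection between the two borons of 8, secured by the steric difference between CH2–B and CH–B and by the slight excess of 8, and α-O deprotonation in preference to aryl ortho-lithiation, secured by the directing benzoate carbonyl at −78 °C in Et2O. Because the two halves are made enantioenriched independently, the minor enantiomers should end up mainly in anti diastereomers that chromatography removes.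

Step 7
Reactants: 12 (3S,5R)-1-[4-(benzyloxy)-3-methoxyphenyl]-7-[4-(benzyloxy)-3,5-dimethoxyphenyl]heptane-3,5-diol
Product: 13 (3S,5R)-1-(4-hydroxy-3-methoxyphenyl)-7-(4-hydroxy-3,5-dimethoxyphenyl)heptane-3,5-diol
Conditions: H2 (1 atm), 10% Pd/C, EtOAc/MeOH, rt
Reagents that add atoms: none
Why: Hydrogenolysis of the two benzyl aryl ethers over Pd/C; the secondary alcohols are not benzylic and neither stereocentre is touched.

Compound list
1 | 3-(4-hydroxy-3-methoxyphenyl)propan-1-ol | COc1cc(CCCO)ccc1O | starting material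
2 | 3-[4-(benzyloxy)-3-methoxyphenyl]propan-1-ol | COc1cc(CCCO)ccc1OCc1ccccc1 | intermediate
3 | 3-[4-(benzyloxy)-3-methoxyphenyl]propyl 2,4,6-triisopropylbenzoate | COc1cc(CCCOC(=O)c2c(C(C)C)cc(C(C)C)cc2C(C)C)ccc1OCc1ccccc1 | intermediate
4 | 4-bromo-2,6-dimethoxyphenol | COc1cc(Br)cc(OC)c1O | starting material
5 | 2-(benzyloxy)-5-bromo-1,3-dimethoxybenzene | COc1cc(Br)cc(OC)c1OCc1ccccc1 | intermediate
6 | but-3-en-1-ylzinc bromide | C=CCC[Zn]Br | starting material
7 | 2-(benzyloxy)-5-(but-3-en-1-yl)-1,3-dimethoxybenzene | C=CCCc1cc(OC)c(OCc2ccccc2)c(OC)c1 | intermediate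
8 | (S)-2,2'-{4-[4-(benzyloxy)-3,5-dimethoxyphenyl]butane-1,2-diyl}bis(4,4,5,5-tetramethyl-1,3,2-dioxaborolane) | CC1(C)OB(C[C@H](B2OC(C)(C)C(C)(C)O2)CCc2cc(OC)c(OCc3ccccc3)c(OC)c2)OC1(C)C | intermediate
9 | (R)-3-[4-(benzyloxy)-3-methoxyphenyl]-1-lithiopropyl 2,4,6-triisopropylbenzoate ((+)-sparteine complex) | COc1cc(CC[C@H](OC(=O)c2c(C(C)C)cc(C(C)C)cc2C(C)C)[Li])ccc1OCc1ccccc1 | intermediate (not isolated)
10 | lithium boronate complex: the primary boron of 8 bonded to the carbanion carbon of 9; (R) at the benzoate-bearing carbon, (S) at the secondary C–B carbon | [Li+].COc1cc(CC[C@H](OC(=O)c2c(C(C)C)cc(C(C)C)cc2C(C)C)[B-]2(C[C@H](B3OC(C)(C)C(C)(C)O3)CCc3cc(OC)c(OCc4ccccc4)c(OC)c3)OC(C)(C)C(C)(C)O2)ccc1OCc1ccccc1 | intermediate (not isolated)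
11 | 2,2'-{(3S,5R)-1-[4-(benzyloxy)-3-methoxyphenyl]-7-[4-(benzyloxy)-3,5-dimethoxyphenyl]heptane-3,5-diyl}bis(4,4,5,5-tetramethyl-1,3,2-dioxaborolane) | COc1cc(CC[C@H](B2OC(C)(C)C(C)(C)O2)C[C@H](B2OC(C)(C)C(C)(C)O2)CCc2cc(OC)c(OCc3ccccc3)c(OC)c2)ccc1OCc1ccccc1 | intermediate (not isolated)
12 | (3S,5R)-1-[4-(benzyloxy)-3-methoxyphenyl]-7-[4-(benzyloxy)-3,5-dimethoxyphenyl]heptane-3,5-diol | COc1cc(CC[C@H](O)C[C@H](O)CCc2cc(OC)c(OCc3ccccc3)c(OC)c2)ccc1OCc1ccccc1 | intermediate
13 | (3S,5R)-1-(4-hydroxy-3-methoxyphenyl)-7-(4-hydroxy-3,5-dimethoxyphenyl)heptane-3,5-diol | COc1cc(CC[C@H](O)C[C@H](O)CCc2cc(OC)c(O)c(OC)c2)ccc1O | target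

Total step count: 7. Longest linear sequence: 5 steps (steps 3, 4, 5, 6, 7, from 4 to 13).

Steps most likely to fail

1. Step 6. What may go wrong: lithiation at the wrong site (ring positions ortho to the ether oxygens or the OCH2Ph group), loss of configuration of the lithiated benzoate before capture, capture by the secondary boron or a second homologation, and incomplete 1,2-migration. The fallback joins the same two carbons by dithiane umpolung and sets C3 afterwards by 1,3-induction; it sets out from 2 and 8 and comes back at 12. Alcohol 2 is oxidised (SO3·pyridine, DMSO, Et3N) to 3-[4-(benzyloxy)-3-methoxyphenyl]propanal F1, which is converted with propane-1,3-dithiol and BF3·OEt2 into 2-{2-[4-(benzyloxy)-3-methoxyphenyl]ethyl}-1,3-dithiane F2. Bis(boronate) 8 is oxidised (NaOH, H2O2) to (R)-4-[4-(benzyloxy)-3,5-dimethoxyphenyl]butane-1,2-diol F3, which NaH and N-tosylimidazole convert, through the primary tosylate (R)-4-[4-(benzyloxy)-3,5-dimethoxyphenyl]-2-hydroxybutyl 4-methylbenzenesulfonate F4, into (R)-2-{2-[4-(benzyloxy)-3,5-dimethoxyphenyl]ethyl}oxirane F5 with the C–O bond at the stereocentre untouched. Deprotonation of F2 (n-BuLi, THF, −20 °C) gives the 2-lithio-1,3-dithiane F6, which should open F5 at its CH2 terminus to give the hydroxy dithiane F7. Dethioketalisation (MeI, CaCO3, aqueous MeCN) gives (R)-1-[4-(benzyloxy)-3-methoxyphenyl]-7-[4-(benzyloxy)-3,5-dimethoxyphenyl]-5-hydroxyheptan-3-one F8, and Narasaka–Prasad reduction (Et2BOMe, NaBH4, THF/MeOH, −78 °C) should deliver the syn diol 12.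

2. Step 5. What may go wrong: poor enantioface discrimination at the unfunctionalised terminal alkene, and alkene isomerisation or hydroboration in competition with diboration. The fallback gives up catalyst control at C5 and relies on diastereomer separation; it sets out from 7 and comes back at 12. Transition-metal-free diboration of 7 (B2pin2, catalytic Cs2CO3, MeOH, THF, 70 °C) gives the racemic 1,2-bis(pinacolboronate) F9. This is taken through step 6 as written: 9 adds to F9 to give the boronate complexes epimeric at C5 F10, which rearrange to the 1,3-bis(pinacolboronates) epimeric at C5 F11. Oxidation in the same flask gives 12 together with its (3S,5S)-anti diastereomer F12, and chromatography should separate the two, C3 still being set by (+)-sparteine.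

3. Step 4. What may go wrong: slow oxidative addition at the electron-rich aryl bromide, β-hydride elimination and re-insertion that move the double bond along the chain, and homocoupling. The fallback reverses the polarity of the two partners; it sets out from 5 and comes back at 7. Magnesium insertion into 5 (Mg, LiCl, THF) gives [4-(benzyloxy)-3,5-dimethoxyphenyl]magnesium bromide F13, and copper-catalysed Kochi-type coupling with 4-bromobut-1-ene (Li2CuCl4 cat., THF/NMP, 0 °C → rt) should give 7.

Further compounds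
F1 | step 6 | 3-[4-(benzyloxy)-3-methoxyphenyl]propanal | COc1cc(CCC=O)ccc1OCc1ccccc1
F2 | step 6 | 2-{2-[4-(benzyloxy)-3-methoxyphenyl]ethyl}-1,3-dithiane | COc1cc(CCC2SCCCS2)ccc1OCc1ccccc1
F3 | step 6 | (R)-4-[4-(benzyloxy)-3,5-dimethoxyphenyl]butane-1,2-diol | OC[C@H](O)CCc1cc(OC)c(OCc2ccccc2)c(OC)c1
F4 | step 6 | (R)-4-[4-(benzyloxy)-3,5-dimethoxyphenyl]-2-hydroxybutyl 4-methylbenzenesulfonate | Cc1ccc(S(=O)(=O)OC[C@H](O)CCc2cc(OC)c(OCc3ccccc3)c(OC)c2)cc1
F5 | step 6 | (R)-2-{2-[4-(benzyloxy)-3,5-dimethoxyphenyl]ethyl}oxirane | C1[C@H](O1)CCc1cc(OC)c(OCc2ccccc2)c(OC)c1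
F6 | step 6 | 2-lithio-2-{2-[4-(benzyloxy)-3-methoxyphenyl]ethyl}-1,3-dithiane | COc1cc(CCC2([Li])SCCCS2)ccc1OCc1ccccc1
F7 | step 6 | (R)-1-(2-{2-[4-(benzyloxy)-3-methoxyphenyl]ethyl}-1,3-dithian-2-yl)-4-[4-(benzyloxy)-3,5-dimethoxyphenyl]butan-2-ol | COc1cc(CCC2(C[C@H](O)CCc3cc(OC)c(OCc4ccccc4)c(OC)c3)SCCCS2)ccc1OCc1ccccc1
F8 | step 6 | (R)-1-[4-(benzyloxy)-3-methoxyphenyl]-7-[4-(benzyloxy)-3,5-dimethoxyphenyl]-5-hydroxyheptan-3-one | COc1cc(CCC(=O)C[C@H](O)CCc2cc(OC)c(OCc3ccccc3)c(OC)c2)ccc1OCc1ccccc1
F9 | step 5 | racemic 2,2'-{4-[4-(benzyloxy)-3,5-dimethoxyphenyl]butane-1,2-diyl}bis(4,4,5,5-tetramethyl-1,3,2-dioxaborolane) | CC1(C)OB(CC(B2OC(C)(C)C(C)(C)O2)CCc2cc(OC)c(OCc3ccccc3)c(OC)c2)OC1(C)C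
F10 | step 5 | lithium boronate complexes of 9 with F9, (R) at the benzoate-bearing carbon, epimeric at C5 | [Li+].COc1cc(CC[C@H](OC(=O)c2c(C(C)C)cc(C(C)C)cc2C(C)C)[B-]2(CC(B3OC(C)(C)C(C)(C)O3)CCc3cc(OC)c(OCc4ccccc4)c(OC)c3)OC(C)(C)C(C)(C)O2)ccc1OCc1ccccc1
F11 | step 5 | (3S)-1,3-bis(pinacolboronates) epimeric at C5 | COc1cc(CC[C@H](B2OC(C)(C)C(C)(C)O2)CC(B2OC(C)(C)C(C)(C)O2)CCc2cc(OC)c(OCc3ccccc3)c(OC)c2)ccc1OCc1ccccc1
F12 | step 5 | (3S,5S)-1-[4-(benzyloxy)-3-methoxyphenyl]-7-[4-(benzyloxy)-3,5-dimethoxyphenyl]heptane-3,5-diol | COc1cc(CC[C@H](O)C[C@@H](O)CCc2cc(OC)c(OCc3ccccc3)c(OC)c2)ccc1OCc1ccccc1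
F13 | step 4 | [4-(benzyloxy)-3,5-dimethoxyphenyl]magnesium bromide | COc1cc([Mg]Br)cc(OC)c1OCc1ccccc1
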